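**Retrosynthetic overview**
- Ring order: both benzene rings are bought; the only ring made is the pyranone, closed first (acetophenone 1 → enaminone 2 → chromone 3). Ring B arrives intact in iodide 5 (from alcohol 4).
- Key disconnection: the C2–C1' bond between chromone C2 and the ethylene chain. C2 is normally the acceptor carbon of the vinylogous ester; C2–H zincation turns it into nucleophile 6, a β-acylvinyl (homoenolate-type, d3) anion that is also a metalated enol ether (masked acyl anion of the 1,3-diketone).
- Its partner is the CH2–I carbon of 5, itself an electrophile, carried as zinc phenoxide 7. Nickel-catalysed sp2–sp3 coupling gives zinc phenoxide 8, protonated to target 9.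
- Convergent, three steps, no protecting-group steps.

Assumption: the target SMILES has no stereocentre and no stereogenic double bond, so the compound is achiral and no stereocontrol is needed.

**Step 1**
Reactants: 1 1-(2-hydroxy-4,5-dimethoxyphenyl)ethan-1-one
Product: 3 6,7-dimethoxy-4H-chromen-4-one, via enaminone 2 (not isolated)
Conditions: DMF-DMA (1.5 equiv), toluene, 100 °C, 3 h; concentrate; then conc. HCl, CH2Cl2, 40 °C, 1 h
Reagents that add atoms: N,N-dimethylformamide dimethyl acetal, COC(OC)N(C)C
Why: Enaminone chromone synthesis: condensation of the methyl ketone with the amide acetal, then acid-promoted 6-endo addition of the phenol and elimination of dimethylamine closes the pyranone and leaves C2–H free; no stereocentre is formed.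

**Step 2**
Reactants: 4 2-(3-hydroxy-4-methoxyphenyl)ethan-1-ol
Product: 5 5-(2-iodoethyl)-2-methoxyphenol
Conditions: PPh3 (1.2 equiv), I2 (1.2 equiv), imidazole (1.3 equiv), CH2Cl2, 0 °C → rt, 1 h, dark
Reagents that add atoms: iodine, II
Why: Appel (Garegg–Samuelsson) iodination: only the primary alcohol forms an alkoxyphosphonium ion that iodide can displace by SN2, and the phenol is returned on work-up (as with tyrosol); no stereocentre is formed.

**Step 3**
Reactants: 3 6,7-dimethoxy-4H-chromen-4-one; 5 5-(2-iodoethyl)-2-methoxyphenol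
Product: 9 2-[2-(3-hydroxy-4-methoxyphenyl)ethyl]-6,7-dimethoxy-4H-chromen-4-one, via bis(6,7-dimethoxy-4-oxochromen-2-yl)zinc 6 (not isolated), via zinc bis[5-(2-iodoethyl)-2-methoxyphenoxide] 7 (not isolated), via zinc bis(phenoxide) of the coupled product 8 (not isolated)
Conditions: (a) 3 (1.5 equiv), TMP2Zn·2MgCl2·2LiCl (0.8 equiv, stock solution; TMP = 2,2,6,6-tetramethylpiperidin-1-yl), THF, −30 °C, 1.5 h; (b) separately 5 (1.0 equiv), TMP2Zn·2MgCl2·2LiCl (0.5 equiv), THF, −30 °C, 10 min; (c) combine, Ni(acac)2 (10 mol %), 4-(trifluoromethyl)styrene (1.0 equiv), THF/NMP 2:1, −15 °C → 25 °C, 12 h; 1 M HCl work-up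
Reagents that add atoms: none
Why: Proposed new method: MgCl2 bound to the C4 carbonyl steers the zinc amide away from C3–H to the more acidic C2–H (α to the ring oxygen), giving sp2 zinc reagent 6; this transmetalates to nickel and is joined to the primary C–I carbon, with the π-acidic styrene speeding reductive elimination past β-hydride elimination and the phenol held as the non-nucleophilic zinc phenoxide 7. The closest known reaction types are the C2-zincation/Negishi arylation of chromones and the Ni(acac)2/styrene-promoted Negishi coupling of arylzinc reagents with primary alkyl iodides; no stereocentre is formed.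

The base-to-regiochemistry pairing in step 3(a) is from memory of the chromone zincation literature; confirm C2 selectivity on an aliquot (I2 or D2O quench) before committing material.

**Compound list**
1 | 1-(2-hydroxy-4,5-dimethoxyphenyl)ethan-1-one | CC(=O)c1cc(OC)c(OC)cc1O | starting material
2 | (E)-3-(dimethylamino)-1-(2-hydroxy-4,5-dimethoxyphenyl)prop-2-en-1-one | CN(C)/C=C/C(=O)c1cc(OC)c(OC)cc1O | intermediate
3 | 6,7-dimethoxy-4H-chromen-4-one | COc1cc2occc(=O)c2cc1OC | intermediate
4 | 2-(3-hydroxy-4-methoxyphenyl)ethan-1-ol (3-hydroxy-4-methoxyphenethyl alcohol) | COc1ccc(CCO)cc1O | starting material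
5 | 5-(2-iodoethyl)-2-methoxyphenol | COc1ccc(CCI)cc1O | intermediate
6 | bis(6,7-dimethoxy-4-oxo-4H-chromen-2-yl)zinc | COc1cc2oc([Zn]c3cc(=O)c4cc(OC)c(OC)cc4o3)cc(=O)c2cc1OC | intermediate
7 | zinc bis[5-(2-iodoethyl)-2-methoxyphenoxide] | COc1ccc(CCI)cc1O[Zn]Oc1cc(CCI)ccc1OC | intermediate
8 | zinc bis{5-[2-(6,7-dimethoxy-4-oxo-4H-chromen-2-yl)ethyl]-2-methoxyphenoxide} | COc1ccc(CCc2cc(=O)c3cc(OC)c(OC)cc3o2)cc1O[Zn]Oc1cc(CCc2cc(=O)c3cc(OC)c(OC)cc3o2)ccc1OC | intermediate
9 | 2-[2-(3-hydroxy-4-methoxyphenyl)ethyl]-6,7-dimethoxy-4H-chromen-4-one | COc1ccc(CCc2cc(=O)c3cc(OC)c(OC)cc3o2)cc1O | target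

**Totals**
Total steps: 3. Longest linear sequence: 2 (1 → 3 → 9, or 4 → 5 → 9).

**Steps most likely to fail, with fallbacks**

Step 3 (highest risk). The sp2–sp3 coupling of an electron-poor chromonylzinc with a phenethyl iodide is untested. Likely failures are β-hydride elimination to 2-methoxy-5-vinylphenol, protonation of 6 back to 3, or wrong zincation regiochemistry. The fallback keeps the same bond but joins the two carbons as two electrophiles under reduction. It sets out from 3, which is zincated to 6 as above and quenched with I2 (THF, −30 °C → rt) to give 2-iodo-6,7-dimethoxy-4H-chromen-4-one F1. F1 and iodide 5 (free phenol, no base) are then joined by nickel-catalysed cross-electrophile coupling (NiI2 10 mol %, 4,4'-di-tert-butyl-2,2'-bipyridine 10 mol %, zinc dust 2 equiv, NaI, DMA, 60 °C). This comes back to the route at 9.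

Step 2. The free phenol may consume the phosphonium reagent, or iodophenol 5 may self-alkylate on concentration or storage. The fallback changes the protecting-group logic and sets out from 4. Phenoxide-selective benzylation (benzyl bromide, K2CO3, acetone, reflux) gives 2-[3-(benzyloxy)-4-methoxyphenyl]ethan-1-ol F2. The same PPh3/I2/imidazole iodination gives 2-(benzyloxy)-4-(2-iodoethyl)-1-methoxybenzene F3. F3 is coupled with 6 under the step 3 nickel conditions (no phenoxide-forming portion of base needed) to give 2-{2-[3-(benzyloxy)-4-methoxyphenyl]ethyl}-6,7-dimethoxy-4H-chromen-4-one F4. Hydrogenolysis (H2 1 atm, 10% Pd/C, EtOAc, rt, stopped at full debenzylation so the chromone C2=C3 bond is kept) comes back to the route at 9. This costs two extra steps.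

Step 1. DMF-DMA may partly O-methylate the phenol, or the enaminone may cyclise incompletely. The fallback replaces the amide acetal by a Claisen formylation and sets out from 1. NaH (3 equiv) and ethyl formate in THF (0 °C → rt), then acidification, give racemic 2-hydroxy-6,7-dimethoxychroman-4-one F5 (the cyclic hemiacetal of the formyl ketone). Dehydration (conc. HCl in AcOH, 60 °C) comes back to the route at 3.

**Further compounds**
F1 | step 3 | 2-iodo-6,7-dimethoxy-4H-chromen-4-one | COc1cc2oc(I)cc(=O)c2cc1OC
F2 | step 2 | 2-[3-(benzyloxy)-4-methoxyphenyl]ethan-1-ol | COc1ccc(CCO)cc1OCc1ccccc1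
F3 | step 2 | 2-(benzyloxy)-4-(2-iodoethyl)-1-methoxybenzene | COc1ccc(CCI)cc1OCc1ccccc1
F4 | step 2 | 2-{2-[3-(benzyloxy)-4-methoxyphenyl]ethyl}-6,7-dimethoxy-4H-chromen-4-one | COc1ccc(CCc2cc(=O)c3cc(OC)c(OC)cc3o2)cc1OCc1ccccc1
F5 | step 1 | 2-hydroxy-6,7-dimethoxychroman-4-one (racemic hemiacetal) | COc1cc2OC(O)CC(=O)c2cc1OC
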